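The side-chain ketone is masked as a dioxolane. The cuts then follow in this order: the diaryl ether bond between O-2 of ring A and C5 of ring B (isochromanone numbering, C5 then carrying Br), the ring A bonds C1–C2 and C5–C6, the ester bond between the acyl carbon and O-6 of ring B, and last the spiro carbon C3 (both C–O bonds) with the bond C3–C4.
Ring A is a 2-oxy-4-methoxy-6-alkylbenzoyl ring. C1 (bearing the ester C=O) and C6 (bearing the CH2 chain) are therefore the two carbons of a but-2-ynoate triple bond already esterified to O-6 of ring B, and C2–C5 with O-2 and the 4-OMe are the four carbons of 1,3-dimethoxy-1-silyloxybutadiene.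
In the forward direction the oxane carbons arrive as a δ-lactone that acylates a brominated orsellinate at its methyl group, and the lactone and oxane rings close together at the spiro carbon. O-6 is then acylated with the ynoic acid, ring A forms by (4+2) cycloaddition and loss of methanol, the seven-membered ring closes by Ullmann coupling, and the ketal is hydrolysed.
The methyl-bearing carbon (R) comes from (R)-propylene oxide. The spiro carbon (S) is the anomerically favoured epimer (acyloxy O axial, CH3 and benzylic CH2 equatorial on the oxane chair) and is set by acid equilibration, which the last step repeats.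

Key step: step 13

Assumption: under Brønsted acid the spiro acylal epimerises through its oxocarbenium ion. The more stable epimer should result, and conformational analysis of the given SMILES (CH3 and benzylic CH2 cis on the oxane) shows this to be the one drawn in the target.

Step 1
Reactants: 1 (R)-propylene oxide; 2 ethyl propiolate
Product: 4 ethyl (5R)-5-hydroxyhex-2-ynoate, via lithium ethyl propiolate 3 (not isolated)
Conditions: 2, n-BuLi, THF, −78 °C; BF3·OEt2, then 1, −78 °C; H2O quench
Reagents that add atoms: none
Why: BF3-promoted opening of a terminal epoxide by a lithium acetylide (Yamaguchi–Hirao alkynylation) occurs at the unsubstituted carbon, so the C–O bond of the stereocentre is not touched and the R configuration is carried over.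

Step 2
Reactants: 4 ethyl (5R)-5-hydroxyhex-2-ynoate
Product: 6 (6R)-6-methyloxan-2-one, via ethyl (5R)-5-hydroxyhexanoate 5 (not isolated)
Conditions: H2 (1 atm), Pd/C, EtOAc, rt; filter; p-TsOH (cat.), toluene, 80 °C
Reagents that add atoms: none
Why: Catalytic hydrogenation of the alkyne and acid-catalysed lactonisation of the δ-hydroxy ester, driven by loss of ethanol, leave the carbinol stereocentre unchanged.

Step 3
Reactants: 7 methyl orsellinate
Product: 8 methyl 2,4-bis(methoxymethoxy)-6-methylbenzoate
Conditions: NaH, MOMCl, DMF, 0 °C → rt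
Reagents that add atoms: chloromethyl methyl ether (MOMCl), COCCl
Why: Williamson-type O-alkylation of both phenoxides (NaH also frees the hydrogen-bonded 2-OH) gives acetal ethers that tolerate an amide base and fall off in the acid step that closes the spirocycle.

Step 4
Reactants: 8 methyl 2,4-bis(methoxymethoxy)-6-methylbenzoate
Product: 9 methyl 3-bromo-4,6-bis(methoxymethoxy)-2-methylbenzoate
Conditions: NBS, MeCN, 0 °C → rt, dark
Reagents that add atoms: N-bromosuccinimide, O=C1CCC(=O)N1Br
Why: In this electrophilic aromatic bromination the position between the two acetal ethers is shielded, so the halogen enters next to the methyl group (para to one alkoxy group, ortho to the other), as is usual for 2,4-dialkoxy-6-methylbenzoates.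

Step 5
Reactants: 9 methyl 3-bromo-4,6-bis(methoxymethoxy)-2-methylbenzoate; 6 (6R)-6-methyloxan-2-one
Product: 11 methyl 3-bromo-2-[(6R)-6-hydroxy-2-oxoheptyl]-4,6-bis(methoxymethoxy)benzoate (in equilibrium with its cyclic hemiketal), via benzylic lithium species 10 (not isolated)
Conditions: 9 (2 equiv), LiN(iPr)2 (2 equiv), THF, −78 °C; 6 (1 equiv), −78 → −40 °C; AcOH quench
Reagents that add atoms: none
Why: Lateral lithiation of the ortho-toluate (the amide base does not exchange the bromide, which has no ortho hydrogen) and Claisen-type acylation by the lactone open the ring without touching the carbinol centre, while the second equivalent of 10 deprotonates the acidic benzylic ketone and is recovered as 9.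

Step 6
Reactants: 11 methyl 3-bromo-2-[(6R)-6-hydroxy-2-oxoheptyl]-4,6-bis(methoxymethoxy)benzoate
Product: 13 (3S,6'R)-5-bromo-6,8-dihydroxy-6'-methylspiro[isochromane-3,2'-oxan]-1-one, via hydroxy keto acid 12 (not isolated)
Conditions: LiOH, THF/MeOH/H2O, 40 °C; then 3 M HCl, THF, 40 °C
Reagents that add atoms: lithium hydroxide, [Li+].[OH-]
Why: Ketone-assisted saponification is followed by acid hydrolysis of both MOM acetals and dehydrative spiroketalisation of the hydroxy keto acid to the oxaspirolactone, whose spiro centre forms reversibly through the oxocarbenium ion and should settle as the S epimer with CH3 and benzylic CH2 equatorial and the acyloxy oxygen axial (anomeric effect).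

Step 7
Reactants: 14 ethyl 3-oxooctanoate
Product: 15 ethyl 2-(2-pentyl-1,3-dioxolan-2-yl)acetate
Conditions: HOCH2CH2OH, p-TsOH (cat.), toluene, reflux, Dean–Stark
Reagents that add atoms: ethylene glycol, OCCO
Why: Acid-catalysed ketalisation with azeotropic removal of water is the standard protection of a β-keto ester and blocks the later alkyne-to-allenyl-ketone isomerisation.

Step 8
Reactants: 15 ethyl 2-(2-pentyl-1,3-dioxolan-2-yl)acetate
Product: 16 2-(2-pentyl-1,3-dioxolan-2-yl)acetaldehyde
Conditions: i-Bu2AlH (1.05 equiv), CH2Cl2, −78 °C; aq potassium sodium tartrate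
Reagents that add atoms: none
Why: Partial reduction of an ester by i-Bu2AlH stops at the aluminium hemiacetal, which the neighbouring ketal oxygen stabilises by chelation at low temperature and which releases the aldehyde only on work-up.

Step 9
Reactants: 16 2-(2-pentyl-1,3-dioxolan-2-yl)acetaldehyde
Product: 17 2-pentyl-2-(prop-2-yn-1-yl)-1,3-dioxolane
Conditions: dimethyl (1-diazo-2-oxopropyl)phosphonate, K2CO3, MeOH, 0 °C → rt
Reagents that add atoms: dimethyl (1-diazo-2-oxopropyl)phosphonate, CC(=O)C(=[N+]=[N-])P(=O)(OC)OC
Why: In the Seyferth–Gilbert homologation in its Ohira–Bestmann form the diazomethylphosphonate anion adds to the aldehyde and the alkylidene carbene left after loss of phosphate and N2 undergoes a 1,2-hydrogen shift, under a base mild enough to avoid β-elimination of a ketal oxygen.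

Step 10
Reactants: 17 2-pentyl-2-(prop-2-yn-1-yl)-1,3-dioxolane
Product: 19 4-(2-pentyl-1,3-dioxolan-2-yl)but-2-ynoic acid, via lithium acetylide 18 (not isolated)
Conditions: n-BuLi (1.0 equiv), THF, −78 °C; CO2 (g); cold 1 M HCl to pH 3; used directly
Reagents that add atoms: carbon dioxide, O=C=O
Why: Carboxylation of a lithium acetylide is reliable, one equivalent of base removes only the acetylenic proton, and a brief cold acidification spares the dioxolane.

Step 11
Reactants: 20 methyl (E)-3-methoxybut-2-enoate
Product: 22 1,3-dimethoxy-1-(trimethylsilyloxy)buta-1,3-diene, via lithium dienolate 21 (not isolated)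
Conditions: LiN(iPr)2, THF, −78 °C; Me3SiCl, −78 °C → rt; distillation
Reagents that add atoms: chlorotrimethylsilane, C[Si](C)(C)Cl
Why: γ-Deprotonation of the vinylogous carbonate gives the extended enolate, and O-silylation converts it into the cross-conjugated silyl ketene acetal diene, a standard preparation.

Step 12
Reactants: 13 (3S,6'R)-5-bromo-6,8-dihydroxy-6'-methylspiro[isochromane-3,2'-oxan]-1-one; 19 4-(2-pentyl-1,3-dioxolan-2-yl)but-2-ynoic acid
Product: 23 (3S,6'R)-5-bromo-8-hydroxy-6'-methyl-1-oxospiro[isochromane-3,2'-oxan]-6-yl 4-(2-pentyl-1,3-dioxolan-2-yl)but-2-ynoate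
Conditions: DCC, DMAP (5 mol %), CH2Cl2, 0 °C
Reagents that add atoms: none
Why: Steglich esterification acylates only the acidic 6-OH because the 8-OH is hydrogen-bonded to the lactone carbonyl, the selectivity used in classical depside couplings, and little DMAP at 0 °C avoids alkyne-to-allene isomerisation.

Step 13
Reactants: 23 (3S,6'R)-5-bromo-8-hydroxy-6'-methyl-1-oxospiro[isochromane-3,2'-oxan]-6-yl 4-(2-pentyl-1,3-dioxolan-2-yl)but-2-ynoate; 22 1,3-dimethoxy-1-(trimethylsilyloxy)buta-1,3-diene
Product: 27 (3S,6'R)-5-bromo-8-hydroxy-6'-methyl-1-oxospiro[isochromane-3,2'-oxan]-6-yl 2-hydroxy-4-methoxy-6-[(2-pentyl-1,3-dioxolan-2-yl)methyl]benzoate, via 8-O-trimethylsilyl ynoate 24 (not isolated), via cyclohexa-1,4-diene cycloadduct 25 (not isolated), via bis(trimethylsilyl) depside 26 (not isolated)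
Conditions: N,O-bis(trimethylsilyl)acetamide (BSA), toluene, 60 °C; 22 (4 equiv, in portions), 125 °C, sealed tube; then 10 % aq citric acid, THF, rt
Reagents that add atoms: none
Why: After transient silylation of the 8-OH, the electron-rich diene and the electron-poor triple bond of 24 combine in a concerted, asynchronous, normal-electron-demand (4+2) cycloaddition in which the CH2 terminus of 22 bonds to the alkyne carbon bearing the CH2 chain (ring A C5–C6) and the ketene acetal carbon bonds to the ester-bearing alkyne carbon (ring A C1–C2), giving 25. At the reaction temperature 25 expels methanol from its mixed ketal carbon to give arene 26, and the mild acid work-up removes both trimethylsilyl groups while sparing the dioxolane, which leaves the ring A phenol hydrogen-bonded to the ester carbonyl. The closest known reaction type is the Diels–Alder/aromatisation of 1,3-dioxygenated silyl ketene acetal dienes with alkynoates to give resorcylates. Ring A is the only ring closed and arises by intermolecular cycloaddition with both C–C bonds made in one event, and the only new stereocentre, the ketal carbon of 25, is erased on aromatisation, so nothing has to be controlled and the remote R and S centres stay untouched under neutral conditions. The step needs regioselectivity, which is secured because the largest diene HOMO coefficient lies at the CH2 terminus (pushed by the oxygens at C1 and C3) and the largest LUMO coefficient lies at the β-carbon of the ynoate, a polarisation strengthened by the electron-poor bromoaryl ester. The excess diene scavenges the liberated methanol so that the aryl ester is not transesterified.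

Step 14
Reactants: 27 (3S,6'R)-5-bromo-8-hydroxy-6'-methyl-1-oxospiro[isochromane-3,2'-oxan]-6-yl 2-hydroxy-4-methoxy-6-[(2-pentyl-1,3-dioxolan-2-yl)methyl]benzoate
Product: 28 depsidone ketal (the target with the side-chain ketone as its 1,3-dioxolane; spiro carbon S, methyl-bearing carbon R)
Conditions: CuI (30 mol %), N,N-dimethylglycine (60 mol %), Cs2CO3 (3.5 equiv), degassed 1,4-dioxane (0.005 M), Ar, 95 °C
Reagents that add atoms: none
Why: In this intramolecular Ullmann diaryl ether synthesis with monovalent copper the ring A phenoxide, held beside C5–Br by the ester, closes the seven-membered ring, while the 8-phenoxide formed by the excess base cannot reach C5 and makes ring B too electron-rich for Smiles-type ipso attack at C6.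

Step 15
Reactants: 28 depsidone ketal
Product: 29 CNP0301127.1 (target; spiro carbon S, methyl-bearing carbon R)
Conditions: 1 M aq HCl, THF, rt → 35 °C
Reagents that add atoms: water, O
Why: Acid-catalysed ketal hydrolysis frees the 2-oxoheptyl ketone, dilute acid at this temperature leaves the aryl ester and the lactone intact, and any reversible opening of the spiro acylal recloses to the thermodynamically favoured S epimer.

Compound list
1 | (R)-propylene oxide | C[C@@H]1CO1 | starting material
2 | ethyl propiolate | C#CC(=O)OCC | starting material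
3 | lithium ethyl propiolate | [Li]C#CC(=O)OCC | intermediate
4 | ethyl (5R)-5-hydroxyhex-2-ynoate | C[C@@H](O)CC#CC(=O)OCC | intermediate
5 | ethyl (5R)-5-hydroxyhexanoate | C[C@@H](O)CCCC(=O)OCC | intermediate
6 | (6R)-6-methyloxan-2-one | C[C@@H]1CCCC(=O)O1 | intermediate
7 | methyl orsellinate (methyl 2,4-dihydroxy-6-methylbenzoate) | COC(=O)c1c(C)cc(O)cc1O | starting material
8 | methyl 2,4-bis(methoxymethoxy)-6-methylbenzoate | COCOc1cc(C)c(C(=O)OC)c(OCOC)c1 | intermediate
9 | methyl 3-bromo-4,6-bis(methoxymethoxy)-2-methylbenzoate | COCOc1cc(OCOC)c(C(=O)OC)c(C)c1Br | intermediate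
10 | benzylic lithium derivative of 9 (methyl 3-bromo-2-(lithiomethyl)-4,6-bis(methoxymethoxy)benzoate) | COCOc1cc(OCOC)c(C(=O)OC)c(C[Li])c1Br | intermediate
11 | methyl 3-bromo-2-[(6R)-6-hydroxy-2-oxoheptyl]-4,6-bis(methoxymethoxy)benzoate | COCOc1cc(OCOC)c(C(=O)OC)c(CC(=O)CCC[C@@H](C)O)c1Br | intermediate
12 | 3-bromo-2-[(6R)-6-hydroxy-2-oxoheptyl]-4,6-bis(methoxymethoxy)benzoic acid | COCOc1cc(OCOC)c(C(=O)O)c(CC(=O)CCC[C@@H](C)O)c1Br | intermediate
13 | (3S,6'R)-5-bromo-6,8-dihydroxy-6'-methylspiro[isochromane-3,2'-oxan]-1-one | Oc1cc(O)c2c(c1Br)C[C@]1(CCC[C@@H](C)O1)OC2=O | intermediate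
14 | ethyl 3-oxooctanoate | CCCCCC(=O)CC(=O)OCC | starting material
15 | ethyl 2-(2-pentyl-1,3-dioxolan-2-yl)acetate | CCCCCC1(CC(=O)OCC)OCCO1 | intermediate
16 | 2-(2-pentyl-1,3-dioxolan-2-yl)acetaldehyde | CCCCCC1(CC=O)OCCO1 | intermediate
17 | 2-pentyl-2-(prop-2-yn-1-yl)-1,3-dioxolane | CCCCCC1(CC#C)OCCO1 | intermediate
18 | lithium acetylide of 17 | CCCCCC1(CC#C[Li])OCCO1 | intermediate
19 | 4-(2-pentyl-1,3-dioxolan-2-yl)but-2-ynoic acid | CCCCCC1(CC#CC(=O)O)OCCO1 | intermediate
20 | methyl (E)-3-methoxybut-2-enoate | CO/C(C)=C/C(=O)OC | starting material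
21 | lithium dienolate of 20 | [Li]OC(OC)=CC(OC)=C | intermediate
22 | 1,3-dimethoxy-1-(trimethylsilyloxy)buta-1,3-diene | COC(O[Si](C)(C)C)=CC(OC)=C | intermediate
23 | (3S,6'R)-5-bromo-8-hydroxy-6'-methyl-1-oxospiro[isochromane-3,2'-oxan]-6-yl 4-(2-pentyl-1,3-dioxolan-2-yl)but-2-ynoate | CCCCCC1(OCCO1)CC#CC(=O)Oc1cc(O)c2c(c1Br)C[C@]1(CCC[C@@H](C)O1)OC2=O | intermediate
24 | 8-O-trimethylsilyl ether of 23 | CCCCCC1(OCCO1)CC#CC(=O)Oc1cc(O[Si](C)(C)C)c2c(c1Br)C[C@]1(CCC[C@@H](C)O1)OC2=O | intermediate
25 | (3S,6'R)-5-bromo-6'-methyl-1-oxo-8-(trimethylsilyloxy)spiro[isochromane-3,2'-oxan]-6-yl 4,6-dimethoxy-2-[(2-pentyl-1,3-dioxolan-2-yl)methyl]-6-(trimethylsilyloxy)cyclohexa-1,4-diene-1-carboxylate (ketal carbon C6 of the diene ring unassigned) | CCCCCC1(OCCO1)CC2=C(C(=O)Oc3cc(O[Si](C)(C)C)c4c(c3Br)C[C@]3(CCC[C@@H](C)O3)OC4=O)C(OC)(O[Si](C)(C)C)C=C(OC)C2 | intermediate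
26 | bis(trimethylsilyl) ether of 27 (ring A O-2 and ring B O-8) | CCCCCC1(OCCO1)Cc1cc(OC)cc(O[Si](C)(C)C)c1C(=O)Oc1cc(O[Si](C)(C)C)c2c(c1Br)C[C@]1(CCC[C@@H](C)O1)OC2=O | intermediate
27 | (3S,6'R)-5-bromo-8-hydroxy-6'-methyl-1-oxospiro[isochromane-3,2'-oxan]-6-yl 2-hydroxy-4-methoxy-6-[(2-pentyl-1,3-dioxolan-2-yl)methyl]benzoate | CCCCCC1(OCCO1)Cc1cc(OC)cc(O)c1C(=O)Oc1cc(O)c2c(c1Br)C[C@]1(CCC[C@@H](C)O1)OC2=O | intermediate
28 | depsidone ketal (target with the 2-oxoheptyl ketone as 1,3-dioxolane; spiro S, CHCH3 R) | CCCCCC1(OCCO1)Cc1cc(OC)cc2c1C(=O)Oc1cc(O)c3c(c1O2)C[C@]1(CCC[C@@H](C)O1)OC3=O | intermediate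
29 | CNP0301127.1 (spiro S, CHCH3 R) | CCCCCC(=O)Cc1cc(OC)cc2c1C(=O)Oc1cc(O)c3c(c1O2)C[C@]1(CCC[C@@H](C)O1)OC3=O | target

Total step count: 15.
Longest linear sequence: 8 steps (for example steps 3, 4, 5, 6, 12, 13, 14, 15). The branches from 1 and from 14 are equally long.

Steps most likely to fail

Step 14. Copper may insert only slowly into the doubly ortho-substituted, electron-rich C–Br bond. Hydrodebromination, cleavage of the aryl ester by carbonate, or ipso attack of the ring A phenoxide at C6 with migration of ring B from the ester oxygen to the phenol oxygen (Smiles rearrangement) could then take over.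
The fallback replaces the halide coupling under hot carbonate by an oxidative boron-to-oxygen coupling under amine base. It sets out from 27. Miyaura borylation (Pd(OAc)2, SPhos, B2pin2, KOAc, dioxane, 80 °C) would give the pinacol boronate F1. An intramolecular Chan–Lam coupling with divalent copper (Cu(OAc)2, pyridine, 4 Å molecular sieves, CH2Cl2, air, rt, high dilution) would close the ether and come back to the route at 28.

Step 13. The β-alkyl-substituted triple bond may react too slowly at temperatures the diene survives, and the activated aryl ester may transfer its acyl group to the liberated methanol.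
The fallback runs the same cycloaddition on a robust simple ester and forms the depside ester afterwards. It sets out from 19.
- Esterification (BnOH, DCC, DMAP, CH2Cl2, 0 °C) would give the benzyl ynoate F2.
- Heating F2 neat with 22 at 140–150 °C would lead through the cycloadduct F3 and the aryl silyl ether F4 to the benzyl resorcylate F5 after citric acid work-up.
- Hydrogenolysis (H2, Pd/C, EtOAc) would give the ring A acid F6.
- Carbodiimide coupling of F6 with 13 (DCC, toluene, rt), selective for the 6-OH as in step 12, would come back to the route at 27.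

Step 5. The benzylic anion may deprotonate the lactone instead of adding to it, and the released alkoxide may start uncontrolled cyclisations onto the methyl ester.
The fallback uses a non-enolising acyl donor with the alcohol masked. It sets out from 6.
- Aminolysis (MeNH(OMe)·HCl, i-PrMgCl, THF, −20 °C) would give the hydroxy Weinreb amide F7.
- Silylation (TBSCl, imidazole, DMF) would give the silyl ether F8.
- Acylation of 10 (from 9 and LiN(iPr)2, THF, −78 °C) with F8 would give the silylated keto ester F9 through a chelated tetrahedral intermediate that collapses only on quenching.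
- Desilylation (HF·pyridine, MeCN, 0 °C) would come back to the route at 11.

Further compounds
F1 | step 14 | (3S,6'R)-8-hydroxy-6'-methyl-1-oxo-5-(4,4,5,5-tetramethyl-1,3,2-dioxaborolan-2-yl)spiro[isochromane-3,2'-oxan]-6-yl 2-hydroxy-4-methoxy-6-[(2-pentyl-1,3-dioxolan-2-yl)methyl]benzoate | CCCCCC1(OCCO1)Cc1cc(OC)cc(O)c1C(=O)Oc1cc(O)c2c(c1B5OC(C)(C)C(C)(C)O5)C[C@]1(CCC[C@@H](C)O1)OC2=O
F2 | step 13 | benzyl 4-(2-pentyl-1,3-dioxolan-2-yl)but-2-ynoate | CCCCCC1(OCCO1)CC#CC(=O)OCc1ccccc1
F3 | step 13 | benzyl 4,6-dimethoxy-2-[(2-pentyl-1,3-dioxolan-2-yl)methyl]-6-(trimethylsilyloxy)cyclohexa-1,4-diene-1-carboxylate | CCCCCC1(OCCO1)CC1=C(C(=O)OCc2ccccc2)C(OC)(O[Si](C)(C)C)C=C(OC)C1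
F4 | step 13 | benzyl 4-methoxy-2-[(2-pentyl-1,3-dioxolan-2-yl)methyl]-6-(trimethylsilyloxy)benzoate | CCCCCC1(OCCO1)Cc1cc(OC)cc(O[Si](C)(C)C)c1C(=O)OCc1ccccc1
F5 | step 13 | benzyl 2-hydroxy-4-methoxy-6-[(2-pentyl-1,3-dioxolan-2-yl)methyl]benzoate | CCCCCC1(OCCO1)Cc1cc(OC)cc(O)c1C(=O)OCc1ccccc1
F6 | step 13 | 2-hydroxy-4-methoxy-6-[(2-pentyl-1,3-dioxolan-2-yl)methyl]benzoic acid | CCCCCC1(OCCO1)Cc1cc(OC)cc(O)c1C(=O)O
F7 | step 5 | (5R)-5-hydroxy-N-methoxy-N-methylhexanamide | C[C@@H](O)CCCC(=O)N(C)OC
F8 | step 5 | (5R)-5-(tert-butyldimethylsilyloxy)-N-methoxy-N-methylhexanamide | C[C@@H](O[Si](C)(C)C(C)(C)C)CCCC(=O)N(C)OC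
F9 | step 5 | methyl 3-bromo-2-[(6R)-6-(tert-butyldimethylsilyloxy)-2-oxoheptyl]-4,6-bis(methoxymethoxy)benzoate | COCOc1cc(OCOC)c(C(=O)OC)c(CC(=O)CCC[C@@H](C)O[Si](C)(C)C(C)(C)C)c1Br
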